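Ring B bears oxygen on five neighbouring carbons (B3, B4, B5, B6, B1) and hydrogen only on B2, so it is built rather than bought: B1, B6, B5 and B4 come from a squarate and B3–B2 from a 1-ethoxyvinyl group. The precursor is a 4-(1-ethoxyvinyl)-3,4-dimethoxycyclobutenone that already carries the complete CDEF tetramer as its C2 aryloxy group. On heating it opens to a dienylketene, which closes the B2–B1 bond and aromatises, creating ring B, its full oxygen pattern and a single free phenol (B1-OH) in one operation. Rings E, D, C and A are added by copper-catalysed etherification of bromobenzaldehydes followed by Baeyer–Villiger oxidation.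

Key step: step 10

Remark on stereochemistry: the target has no stereocentre and no hindered axis, so it is achiral and no enantiomer has to be selected. The only stereocentre on the route (the carbinol carbon of the cyclobutenone) is racemic and is destroyed in the key step.

Labels: rings run from A (2,4,6-trihydroxyphenoxy end) to F (3,4,5-trihydroxyphenoxy end).
- B1 bears O–A, B2 bears H, B3–B5 bear OH, and B6 bears O–C. Ring D is numbered the same way (D1 O–C, D6 O–E).
- C4 and E4 bear the ethers to D and F.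
- "CDEF-aryl" means 4-{2-[3,5-dimethoxy-4-(3,4,5-trimethoxyphenoxy)phenoxy]-3,4,5-trimethoxyphenoxy}-3,5-dimethoxyphenyl.

Design notes:
- Aryloxide is a better leaving group than methoxide, so replacing OMe of a dialkyl squarate by OAr is an uphill equilibrium. The aryloxy squarate is therefore made irreversibly from the squarate ester chloride.
- The carbinol oxygen (future B4) is methylated before heating. The ring expansion then gives a monophenol, not an oxidation-prone hydroquinone with two competing hydroxyls. The extra methyl group falls in the final ether cleavage.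
- Ring A enters as a formyl-activated aryl bromide, and the formyl group is then exchanged for OH. An electron-rich trimethoxyaryl halide would be a much poorer coupling partner for a late, valuable phenol.

Step 1
Reactants: 1 3,4,5-trimethoxyphenol; 2 4-bromo-3,5-dimethoxybenzaldehyde
Product: 3 3,5-dimethoxy-4-(3,4,5-trimethoxyphenoxy)benzaldehyde (EF aldehyde)
Conditions: CuI (10 mol%), picolinic acid (20 mol%), K3PO4, DMSO, 90 °C, Ar
Reagents that add atoms: none
Why: Ullmann-type copper-catalysed diaryl ether synthesis, in which phenol 1 is electron-rich and free at both ortho positions, the para-formyl group of 2 eases activation of the C–Br bond, the picolinate-ligated copper system tolerates ortho substituents next to the halide, and the non-enolisable aldehyde is inert to K3PO4.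

Step 2
Reactants: 3 EF aldehyde
Product: 5 3,5-dimethoxy-4-(3,4,5-trimethoxyphenoxy)phenol (EF phenol), via EF aryl formate 4 (not isolated)
Conditions: mCPBA, CH2Cl2, 0 °C to rt; aq. NaHCO3 wash; K2CO3 (cat.), MeOH, rt, Ar
Reagents that add atoms: mCPBA (3-chloroperbenzoic acid), OOC(=O)c1cccc(Cl)c1
Why: Baeyer–Villiger oxidation of an electron-rich benzaldehyde (Dakin-type outcome), in which the oxygenated aryl group of the Criegee adduct migrates in preference to hydrogen, as in the standard conversion of 3,4,5-trialkoxybenzaldehydes into phenols, and catalytic carbonate in methanol then transesterifies the formate without touching the ethers.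

Step 3
Reactants: 5 EF phenol; 6 2-bromo-3,4,5-trimethoxybenzaldehyde
Product: 7 2-[3,5-dimethoxy-4-(3,4,5-trimethoxyphenoxy)phenoxy]-3,4,5-trimethoxybenzaldehyde (DEF aldehyde)
Conditions: CuI (10 mol%), picolinic acid (20 mol%), K3PO4, DMSO, 100 °C, Ar
Reagents that add atoms: none
Why: Ullmann-type coupling in which the nucleophile is unhindered at E1 and the ortho-formyl group of 6 both activates the flanked C–Br bond and can hold copper next to it, which makes 2-halobenzaldehydes good substrates for this reaction.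

Step 4
Reactants: 7 DEF aldehyde
Product: 9 2-[3,5-dimethoxy-4-(3,4,5-trimethoxyphenoxy)phenoxy]-3,4,5-trimethoxyphenol (DEF phenol), via DEF aryl formate 8 (not isolated)
Conditions: mCPBA, CH2Cl2, 0 °C to rt; aq. NaHCO3 wash; K2CO3 (cat.), MeOH, rt, Ar
Reagents that add atoms: mCPBA (3-chloroperbenzoic acid), OOC(=O)c1cccc(Cl)c1
Why: Baeyer–Villiger oxidation in which the migrating ring D carries an ortho aryloxy and a para methoxy donor, so aryl migration should dominate and D1-OH is unveiled next to the D6 ether, completing the five-oxygen pattern of ring D.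

Step 5
Reactants: 9 DEF phenol; 2 4-bromo-3,5-dimethoxybenzaldehyde
Product: 10 4-{2-[3,5-dimethoxy-4-(3,4,5-trimethoxyphenoxy)phenoxy]-3,4,5-trimethoxyphenoxy}-3,5-dimethoxybenzaldehyde (CDEF aldehyde)
Conditions: CuI (20 mol%), picolinic acid (40 mol%), K3PO4, DMSO, 105 °C, Ar
Reagents that add atoms: none
Why: Ullmann-type coupling that gives a diaryl ether with three ortho substituents, a degree of crowding within the known reach of the CuI/picolinic acid system, with higher loading and temperature compensating for the ortho aryloxy group of 9.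

Step 6
Reactants: 10 CDEF aldehyde
Product: 12 4-{2-[3,5-dimethoxy-4-(3,4,5-trimethoxyphenoxy)phenoxy]-3,4,5-trimethoxyphenoxy}-3,5-dimethoxyphenol (CDEF phenol), via CDEF aryl formate 11 (not isolated)
Conditions: mCPBA, CH2Cl2, 0 °C to rt; aq. NaHCO3 wash; K2CO3 (cat.), MeOH, rt, Ar
Reagents that add atoms: mCPBA (3-chloroperbenzoic acid), OOC(=O)c1cccc(Cl)c1
Why: Baeyer–Villiger oxidation of the same 4-aryloxy-3,5-dimethoxybenzaldehyde type as in step 2, followed by mild formate methanolysis, should give a phenol that is free at both ortho positions.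

Step 7
Reactants: 13 3,4-dichlorocyclobut-3-ene-1,2-dione (squaric acid dichloride)
Product: 14 3-chloro-4-methoxycyclobut-3-ene-1,2-dione (methyl squarate chloride)
Conditions: MeOH (1.0 equiv), CH2Cl2, 0 °C to rt, N2 sweep
Reagents that add atoms: methanol, CO
Why: Addition–elimination at a vinylogous acid chloride, in which the methoxy group introduced first donates into the ring and deactivates the remaining C–Cl bond, so one equivalent of methanol should stop at the known ester chloride stage.

Step 8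
Reactants: 12 CDEF phenol; 14 methyl squarate chloride
Product: 16 3-(CDEF-aryloxy)-4-methoxycyclobut-3-ene-1,2-dione, via sodium CDEF phenoxide 15 (not isolated)
Conditions: NaH, THF, 0 °C; cannulated into 14 (1.2 equiv), THF, −78 to −20 °C
Reagents that add atoms: none
Why: Addition–elimination (vinylogous O-acylation of a phenoxide), in which chloride leaves irreversibly from the most electrophilic ring carbon, no methanol or methoxide is present to displace the aryloxy group again, and inverse addition in the cold suppresses a second substitution.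

Step 9
Reactants: 16 aryloxy methoxy squarate; 17 ethyl vinyl ether
Product: 20 rac-2-(CDEF-aryloxy)-4-(1-ethoxyvinyl)-3,4-dimethoxycyclobut-2-en-1-one, via 1-ethoxyvinyllithium 18 (not isolated), via lithium cyclobutenone alkoxide 19 (not isolated)
Conditions: 17 (excess), t-BuLi, THF, −78 to 0 °C; added (1.1 equiv) to 16, THF, −78 °C; MeOTf, −78 to −20 °C; aq. NaHCO3; Et3N-deactivated silica
Reagents that add atoms: methyl triflate, COS(=O)(=O)C(F)(F)F
Why: 1,2-Addition of an organolithium to a squarate carbonyl followed by O-alkylation, in which the carbonyl next to C–OMe is conjugated only with the weakly donating aryloxy oxygen and is flanked by the small methoxy group, whereas the other carbonyl is a vinylogous methyl ester shielded by the large aryloxy group, so electronic and steric bias both send the hard nucleophile to the required carbon at −78 °C, methyl triflate caps the tertiary alkoxide before work-up, and the new stereocentre is racemic and erased in step 10.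

Step 10
Reactants: 20 rac-2-(CDEF-aryloxy)-4-(1-ethoxyvinyl)-3,4-dimethoxycyclobut-2-en-1-one
Product: 23 2-(CDEF-aryloxy)-5-ethoxy-3,4-dimethoxyphenol (BCDEF phenol; B1-OH free), via (Z)-dienylketene 21 (not isolated), via cyclohexa-2,4-dienone 22 (not isolated)
Conditions: PhMe (0.02 M, degassed), 110 °C, base-washed glassware, Ar
Reagents that add atoms: none
Why: Heat breaks the C1–C4 bond of 20 in a conrotatory 4π opening, and the C4 methoxy group, a lone-pair donor, turns outward for torquoelectronic reasons, so the ethoxyvinyl group turns inward and lies next to the ketene in 21. A disrotatory 6π electrocyclisation then joins the vinyl CH2 (B2) to the ketene carbon (B1) and closes the six-membered ring B as dienone 22, whose enolisation to phenol 23 is irreversible and draws the reversible steps forward. This is the thermal ring expansion of squarate-derived 4-alkenylcyclobutenones (Moore rearrangement), known for 4-hydroxy and 4-alkoxy substrates and for alkoxy-substituted alkenyl groups. No stereocentre is formed and the one in 20 disappears. The only selectivity needed is the sense of rotation, which the C4 oxygen secures, because the substitution pattern of ring B was already fixed by the regiochemistry of step 9. Since B4 is a methyl ether, B1-OH is the only free hydroxyl, and no air-sensitive hydroquinone has to be handled or differentiated.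

Step 11
Reactants: 23 BCDEF phenol; 2 4-bromo-3,5-dimethoxybenzaldehyde
Product: 24 4-[2-(CDEF-aryloxy)-5-ethoxy-3,4-dimethoxyphenoxy]-3,5-dimethoxybenzaldehyde (ABCDEF aldehyde)
Conditions: CuI (20 mol%), picolinic acid (40 mol%), K3PO4, DMSO, 105 °C, Ar
Reagents that add atoms: none
Why: Ullmann-type coupling of the same kind as step 5 (a phenol with one ortho aryloxy group and a formyl-activated bromide), in which B1-OH is the only acidic site of 23, so no site selectivity is required.

Step 12
Reactants: 24 ABCDEF aldehyde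
Product: 26 4-[2-(CDEF-aryloxy)-5-ethoxy-3,4-dimethoxyphenoxy]-3,5-dimethoxyphenol (ABCDEF phenol), via ABCDEF aryl formate 25 (not isolated)
Conditions: mCPBA, CH2Cl2, 0 °C to rt; aq. NaHCO3 wash; K2CO3 (cat.), MeOH, rt, Ar
Reagents that add atoms: mCPBA (3-chloroperbenzoic acid), OOC(=O)c1cccc(Cl)c1
Why: Baeyer–Villiger oxidation as in steps 2 and 6 turns the formyl carbon of ring A into the oxygen para to the A–O–B ether, which completes the 2,4,6-trioxygenated phenoxy pattern of ring A.

Step 13
Reactants: 26 ABCDEF phenol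
Product: 27 target CNP0218077.0 (hexadecahydroxy hexamer)
Conditions: BBr3 (ca. 3 equiv per ether), CH2Cl2, −78 °C to rt, Ar; ice-water; EtOAc extraction; Sephadex LH-20 (degassed MeOH)
Reagents that add atoms: none
Why: Lewis acid-mediated cleavage of aryl alkyl ethers, in which bromide attacks the methyl or ethyl carbon of each boron-complexed ether, so all fourteen methyl ethers and the ethyl ether should fall while the five diaryl ether bonds, which offer no sp3 carbon, stay intact, and exclusion of air protects the pyrogallol units.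

Compound list
1 | 3,4,5-trimethoxyphenol | COc1cc(O)cc(OC)c1OC | starting material
2 | 4-bromo-3,5-dimethoxybenzaldehyde | COc1cc(C=O)cc(OC)c1Br | starting material
3 | EF aldehyde | O=Cc1cc(OC)c(Oc2cc(OC)c(OC)c(OC)c2)c(OC)c1 | intermediate
4 | EF aryl formate | O=COc1cc(OC)c(Oc2cc(OC)c(OC)c(OC)c2)c(OC)c1 | intermediate
5 | EF phenol | Oc1cc(OC)c(Oc2cc(OC)c(OC)c(OC)c2)c(OC)c1 | intermediate
6 | 2-bromo-3,4,5-trimethoxybenzaldehyde | O=Cc1cc(OC)c(OC)c(OC)c1Br | starting material
7 | DEF aldehyde | O=Cc1cc(OC)c(OC)c(OC)c1Oc1cc(OC)c(Oc2cc(OC)c(OC)c(OC)c2)c(OC)c1 | intermediate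
8 | DEF aryl formate | O=COc1cc(OC)c(OC)c(OC)c1Oc1cc(OC)c(Oc2cc(OC)c(OC)c(OC)c2)c(OC)c1 | intermediate
9 | DEF phenol | Oc1cc(OC)c(OC)c(OC)c1Oc1cc(OC)c(Oc2cc(OC)c(OC)c(OC)c2)c(OC)c1 | intermediate
10 | CDEF aldehyde | O=Cc1cc(OC)c(Oc2cc(OC)c(OC)c(OC)c2Oc2cc(OC)c(Oc3cc(OC)c(OC)c(OC)c3)c(OC)c2)c(OC)c1 | intermediate
11 | CDEF aryl formate | O=COc1cc(OC)c(Oc2cc(OC)c(OC)c(OC)c2Oc2cc(OC)c(Oc3cc(OC)c(OC)c(OC)c3)c(OC)c2)c(OC)c1 | intermediate
12 | CDEF phenol | Oc1cc(OC)c(Oc2cc(OC)c(OC)c(OC)c2Oc2cc(OC)c(Oc3cc(OC)c(OC)c(OC)c3)c(OC)c2)c(OC)c1 | intermediate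
13 | 3,4-dichlorocyclobut-3-ene-1,2-dione | O=C1C(=O)C(Cl)=C1Cl | starting material
14 | 3-chloro-4-methoxycyclobut-3-ene-1,2-dione | COC1=C(Cl)C(=O)C1=O | intermediate
15 | sodium CDEF phenoxide | [Na+].[O-]c1cc(OC)c(Oc2cc(OC)c(OC)c(OC)c2Oc2cc(OC)c(Oc3cc(OC)c(OC)c(OC)c3)c(OC)c2)c(OC)c1 | intermediate
16 | 3-(CDEF-aryloxy)-4-methoxycyclobut-3-ene-1,2-dione | COC1=C(Oc2cc(OC)c(Oc3cc(OC)c(OC)c(OC)c3Oc3cc(OC)c(Oc4cc(OC)c(OC)c(OC)c4)c(OC)c3)c(OC)c2)C(=O)C1=O | intermediate
17 | ethyl vinyl ether | C=COCC | starting material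
18 | 1-ethoxyvinyllithium | [Li]C(=C)OCC | intermediate
19 | lithium cyclobutenone alkoxide (racemic) | [Li+].[O-]C1(C(=C)OCC)C(OC)=C(Oc2cc(OC)c(Oc3cc(OC)c(OC)c(OC)c3Oc3cc(OC)c(Oc4cc(OC)c(OC)c(OC)c4)c(OC)c3)c(OC)c2)C1=O | intermediate
20 | rac-2-(CDEF-aryloxy)-4-(1-ethoxyvinyl)-3,4-dimethoxycyclobut-2-en-1-one | O=C1C(Oc2cc(OC)c(Oc3cc(OC)c(OC)c(OC)c3Oc3cc(OC)c(Oc4cc(OC)c(OC)c(OC)c4)c(OC)c3)c(OC)c2)=C(OC)C1(OC)C(=C)OCC | intermediate
21 | (Z)-dienylketene (vinyl group cis to the ketene-bearing carbon) | O=C=C(Oc1cc(OC)c(Oc2cc(OC)c(OC)c(OC)c2Oc2cc(OC)c(Oc3cc(OC)c(OC)c(OC)c3)c(OC)c2)c(OC)c1)/C(OC)=C(OC)\C(=C)OCC | intermediate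
22 | 2-(CDEF-aryloxy)-5-ethoxy-3,4-dimethoxycyclohexa-2,4-dien-1-one | O=C1CC(OCC)=C(OC)C(OC)=C1Oc1cc(OC)c(Oc2cc(OC)c(OC)c(OC)c2Oc2cc(OC)c(Oc3cc(OC)c(OC)c(OC)c3)c(OC)c2)c(OC)c1 | intermediate
23 | BCDEF phenol, 2-(CDEF-aryloxy)-5-ethoxy-3,4-dimethoxyphenol | Oc1cc(OCC)c(OC)c(OC)c1Oc1cc(OC)c(Oc2cc(OC)c(OC)c(OC)c2Oc2cc(OC)c(Oc3cc(OC)c(OC)c(OC)c3)c(OC)c2)c(OC)c1 | intermediate
24 | ABCDEF aldehyde | O=Cc1cc(OC)c(Oc2cc(OCC)c(OC)c(OC)c2Oc2cc(OC)c(Oc3cc(OC)c(OC)c(OC)c3Oc3cc(OC)c(Oc4cc(OC)c(OC)c(OC)c4)c(OC)c3)c(OC)c2)c(OC)c1 | intermediate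
25 | ABCDEF aryl formate | O=COc1cc(OC)c(Oc2cc(OCC)c(OC)c(OC)c2Oc2cc(OC)c(Oc3cc(OC)c(OC)c(OC)c3Oc3cc(OC)c(Oc4cc(OC)c(OC)c(OC)c4)c(OC)c3)c(OC)c2)c(OC)c1 | intermediate
26 | ABCDEF phenol | Oc1cc(OC)c(Oc2cc(OCC)c(OC)c(OC)c2Oc2cc(OC)c(Oc3cc(OC)c(OC)c(OC)c3Oc3cc(OC)c(Oc4cc(OC)c(OC)c(OC)c4)c(OC)c3)c(OC)c2)c(OC)c1 | intermediate
27 | CNP0218077.0 (achiral) | Oc1cc(O)c(Oc2cc(O)c(O)c(O)c2Oc2cc(O)c(Oc3cc(O)c(O)c(O)c3Oc3cc(O)c(Oc4cc(O)c(O)c(O)c4)c(O)c3)c(O)c2)c(O)c1 | target

Total step count: 13. Longest linear sequence: 12 (steps 1–6 and 8–13; step 7 is a one-step side branch).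

Steps most likely to fail

Step 9.
- What may go wrong: the organolithium may attack the other carbonyl, or attack the aryloxy-bearing ring carbon with loss of aryloxide. Methylation of the crowded tertiary alkoxide in the cold may also be too slow, so that the alkoxide degrades first.
- Fallback: it sets out from 16 and separates addition from protection. Reagent 18 is added as before, and alkoxide 19 is protonated at −78 °C with saturated NH4Cl to give racemic 2-(CDEF-aryloxy)-4-(1-ethoxyvinyl)-4-hydroxy-3-methoxycyclobut-2-en-1-one F1. This is freed of any regioisomer on triethylamine-deactivated silica and then etherified under neutral conditions (MeI, Ag2O, MeCN, rt, dark), a known way of methylating 4-hydroxycyclobutenones. The fallback comes back to the route at 20.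

Step 10.
- What may go wrong: traces of acid may hydrolyse the enol ether before the ring opens, or the ketene may be captured by adventitious water or by the electron-rich ring C instead of closing onto the vinyl group.
- Fallback: it sets out from 12, gives up the squarate, and builds ring B the way ring D was built.
  - Phenol 12 is coupled with 6 (CuI, picolinic acid, K3PO4, DMSO) to give 2-(CDEF-aryloxy)-3,4,5-trimethoxybenzaldehyde F2.
  - mCPBA converts it into 2-(CDEF-aryloxy)-3,4,5-trimethoxyphenyl formate F3, and methanolysis gives 2-(CDEF-aryloxy)-3,4,5-trimethoxyphenol F4, the all-methyl analogue of 23.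
  - This phenol takes the place of 23. Coupling with 2 gives 4-[2-(CDEF-aryloxy)-3,4,5-trimethoxyphenoxy]-3,5-dimethoxybenzaldehyde F5.
  - Baeyer–Villiger oxidation gives 4-[2-(CDEF-aryloxy)-3,4,5-trimethoxyphenoxy]-3,5-dimethoxyphenyl formate F6, and methanolysis gives 4-[2-(CDEF-aryloxy)-3,4,5-trimethoxyphenoxy]-3,5-dimethoxyphenol F7.
  - BBr3 cleaves all fifteen methyl ethers, and the fallback comes back to the route at 27.

Step 11.
- What may go wrong: copper may be slow to activate the doubly ortho-substituted bromide in the presence of a bulky phenoxide. The bromide would then be reduced and the electron-rich phenoxide oxidised before coupling.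
- Fallback: it sets out from 23 and replaces metal catalysis by addition–elimination. The caesium phenoxide of 23 (Cs2CO3, DMSO, 110–120 °C) attacks 4-fluoro-3,5-dimethoxybenzaldehyde, a catalogue building block. The small fluoride leaving group and the para-formyl acceptor allow an SNAr reaction that is far less sensitive to crowding. It comes back to the route at 24 and makes no compound outside the list (entry F0).

Further compounds
F1 | step 9 | rac-2-(CDEF-aryloxy)-4-(1-ethoxyvinyl)-4-hydroxy-3-methoxycyclobut-2-en-1-one | O=C1C(Oc2cc(OC)c(Oc3cc(OC)c(OC)c(OC)c3Oc3cc(OC)c(Oc4cc(OC)c(OC)c(OC)c4)c(OC)c3)c(OC)c2)=C(OC)C1(O)C(=C)OCC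
F2 | step 10 | 2-(CDEF-aryloxy)-3,4,5-trimethoxybenzaldehyde | O=Cc1cc(OC)c(OC)c(OC)c1Oc1cc(OC)c(Oc2cc(OC)c(OC)c(OC)c2Oc2cc(OC)c(Oc3cc(OC)c(OC)c(OC)c3)c(OC)c2)c(OC)c1
F3 | step 10 | 2-(CDEF-aryloxy)-3,4,5-trimethoxyphenyl formate | O=COc1cc(OC)c(OC)c(OC)c1Oc1cc(OC)c(Oc2cc(OC)c(OC)c(OC)c2Oc2cc(OC)c(Oc3cc(OC)c(OC)c(OC)c3)c(OC)c2)c(OC)c1
F4 | step 10 | 2-(CDEF-aryloxy)-3,4,5-trimethoxyphenol | Oc1cc(OC)c(OC)c(OC)c1Oc1cc(OC)c(Oc2cc(OC)c(OC)c(OC)c2Oc2cc(OC)c(Oc3cc(OC)c(OC)c(OC)c3)c(OC)c2)c(OC)c1
F5 | step 10 | 4-[2-(CDEF-aryloxy)-3,4,5-trimethoxyphenoxy]-3,5-dimethoxybenzaldehyde | O=Cc1cc(OC)c(Oc2cc(OC)c(OC)c(OC)c2Oc2cc(OC)c(Oc3cc(OC)c(OC)c(OC)c3Oc3cc(OC)c(Oc4cc(OC)c(OC)c(OC)c4)c(OC)c3)c(OC)c2)c(OC)c1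
F6 | step 10 | 4-[2-(CDEF-aryloxy)-3,4,5-trimethoxyphenoxy]-3,5-dimethoxyphenyl formate | O=COc1cc(OC)c(Oc2cc(OC)c(OC)c(OC)c2Oc2cc(OC)c(Oc3cc(OC)c(OC)c(OC)c3Oc3cc(OC)c(Oc4cc(OC)c(OC)c(OC)c4)c(OC)c3)c(OC)c2)c(OC)c1
F7 | step 10 | 4-[2-(CDEF-aryloxy)-3,4,5-trimethoxyphenoxy]-3,5-dimethoxyphenol | Oc1cc(OC)c(Oc2cc(OC)c(OC)c(OC)c2Oc2cc(OC)c(Oc3cc(OC)c(OC)c(OC)c3Oc3cc(OC)c(Oc4cc(OC)c(OC)c(OC)c4)c(OC)c3)c(OC)c2)c(OC)c1
F0 | step 11 | none | none
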